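**Retrosynthetic overview**
1. Target 20 ⇒ diol 15 + silyl-protected p-coumaric acid 18 (acylation of C6–OH). The C7=C8(CH3)–C9=O enone ⇒ exo-methylene ketone 14 ⇒ β-silyloxy acrylate 12, so the ester carbon becomes the C8 methyl.
2. C4 carbinol ⇒ i-PrMgCl + C4 ketone 11. 5α-H/6α-OH ⇒ hydroboration of C5=C6 in 8. Both reagents approach anti to the C1 methyl, so C4, C5 and C6 are relayed from C1.
3. Seven-membered ring (C1, C5, C6, C7, C8, C9, C10) ⇒ formal (4+3) of vinylcyclopentene ketal 3 with the rhodium siloxyvinylcarbenoid from 6. The vinyl group is cyclopropanated, then cis-divinylcyclopropane 7 undergoes a strain-releasing Cope shift (new bonds C7–C8 and C1–C10).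
4. Enabling feature: in the seven-membered ring the ketone carbon C9 is the middle atom of the three-carbon unit C8–C9–C10, a 2-oxyallyl unit whose C8 carries one extra carbon. The other four ring atoms C7–C6–C5–C1 are a butadiene whose C5=C1 end is the bond shared with the five-membered ring, with C1 already bearing the methyl group.
5. Ring order: cyclopentene (bought in 1) and arene (bought in 16) → temporary ketal and cyclopropane → seven-membered ring last.

Key step: step 5

Remark on numbering (daucane): C1 quaternary fusion carbon (CH3), C2, C3, C4 carbinol carbon (i-Pr), C5 fusion CH, C6 CH–O, C7 =CH, C8 =C(CH3), C9 C=O, C10 CH2. Azulene locants in the names: C1 = 8a, C4 = 3, C5 = 3a, C6 = 4, C8 = 6, C9 = 7, C10 = 8. β is the face of the C1 methyl.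
Assumption: Rh2(S-PTAD)4 is written as the catalyst enantiomer that leads to (1R,2S)-7. If the sense of induction on this diene is the opposite, the equally available Rh2(R-PTAD)4 is used and nothing else changes.

Step 1
Reactants: 1 2-bromo-3-methylcyclopent-2-en-1-one
Product: 2 6-bromo-7-methyl-1,4-dioxaspiro[4.4]non-6-ene
Conditions: HOCH2CH2OH, p-TsOH·H2O (cat.), benzene, Dean–Stark, reflux
Reagents that add atoms: ethylene glycol, OCCO
Why: Acid-catalysed ketalisation with azeotropic removal of water masks the future C4 ketone, and the α-bromine keeps the double bond in the C5=C1 position; no stereocentre is formed.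

Step 2
Reactants: 2 6-bromo-7-methyl-1,4-dioxaspiro[4.4]non-6-ene
Product: 3 6-ethenyl-7-methyl-1,4-dioxaspiro[4.4]non-6-ene
Conditions: Bu3SnCH=CH2, Pd(PPh3)4 (5 mol %), toluene, 100 °C
Reagents that add atoms: tributyl(vinyl)stannane, C=C[Sn](CCCC)(CCCC)CCCC
Why: Stille coupling of the alkenyl bromide under neutral conditions installs C6 and C7 and leaves the acid-labile ketal intact; no stereocentre is formed.

Step 3
Reactants: 4 methyl acetoacetate
Product: 5 methyl 2-diazo-3-oxobutanoate
Conditions: p-ABSA, Et3N, MeCN, 0 °C → rt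
Reagents that add atoms: 4-acetamidobenzenesulfonyl azide, CC(=O)Nc1ccc(cc1)S(=O)(=O)N=[N+]=[N-]
Why: Regitz diazo transfer to the activated methylene group of a 1,3-dicarbonyl compound.

Step 4
Reactants: 5 methyl 2-diazo-3-oxobutanoate
Product: 6 methyl 3-[(tert-butyldimethylsilyl)oxy]-2-diazobut-3-enoate
Conditions: TBSOTf, Et3N, CH2Cl2, 0 °C
Reagents that add atoms: tert-butyldimethylsilyl triflate, CC(C)(C)[Si](C)(C)OS(=O)(=O)C(F)(F)F
Why: Soft enolisation and O-silylation of the only enolisable position (the acetyl CH3) turns the diazo keto ester into a vinyldiazoacetate that carries C9 as a masked ketone.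

Step 5
Reactants: 3 6-ethenyl-7-methyl-1,4-dioxaspiro[4.4]non-6-ene; 6 methyl 3-[(tert-butyldimethylsilyl)oxy]-2-diazobut-3-enoate
Product: 8 methyl (8aR)-7-[(tert-butyldimethylsilyl)oxy]-3,3-(ethylenedioxy)-8a-methyl-1,2,3,5,8,8a-hexahydroazulene-6-carboxylate, via cis-divinylcyclopropane 7 (not isolated)
Conditions: Rh2(S-PTAD)4 (1 mol %), slow addition of 6 (1.5 equiv), hexanes, −20 °C → rt; then toluene, 80 °C
Reagents that add atoms: none
Why: Loss of N2 from 6 gives a donor/acceptor rhodium vinylcarbenoid that cyclopropanates the only accessible π bond of 3, the monosubstituted vinyl group, and thereby closes the temporary three-membered ring C6–C7–C8 by a concerted asynchronous (2+1) addition. As is general for donor/acceptor carbenoids, the alkene substituent ends up cis to the donor (siloxyvinyl) group and trans to the ester, so 7 is the cis-divinylcyclopropane, and the chiral carboxylate ligand sphere fixes the absolute configuration of C6 and C8. Release of the cyclopropane strain then drives a [3,3]-sigmatropic (Cope) shift through the endo-boat transition state, the only one that gives two cis ring alkenes: C6–C8 breaks, C10–C1 forms and the seven-membered ring is closed. The new quaternary stereocentre C1 is set stereospecifically, because C10 must bond to the face of C5=C1 from which C8 leaves C6 (suprafacial on both allyl halves), so the catalyst-derived configuration of 7 is relayed to C1 while C6 and C8 become sp2. The closest known reaction type is the rhodium-catalysed tandem cyclopropanation/Cope formal (4+3) cycloaddition of siloxyvinyldiazoacetates with 1-vinyl-2-methylcycloalkenes, which also builds methyl-bearing quaternary ring-fusion carbons. The step needs chemoselectivity (vinyl versus tetrasubstituted ring alkene and allylic C–H), cis diastereoselectivity and enantioselectivity, which are secured by the steric difference of the two alkenes, by the donor/acceptor carbenoid and by the catalyst, respectively.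

Step 6
Reactants: 8 methyl (8aR)-7-[(tert-butyldimethylsilyl)oxy]-3,3-(ethylenedioxy)-8a-methyl-1,2,3,5,8,8a-hexahydroazulene-6-carboxylate
Product: 10 methyl (3aS,4S,8aR)-7-[(tert-butyldimethylsilyl)oxy]-3,3-(ethylenedioxy)-4-hydroxy-8a-methyl-1,2,3,3a,4,5,8,8a-octahydroazulene-6-carboxylate, via monoalkylborane 9 (not isolated)
Conditions: BH3·THF, THF, 0 °C → rt; then 30% H2O2, pH 7 phosphate buffer, 0 °C
Reagents that add atoms: borane–tetrahydrofuran, B.C1CCOC1 (boron stays only in 9); hydrogen peroxide, OO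
Why: Syn hydroboration puts boron on the less substituted C6 and hydrogen on C5 from the α face, opposite to the pseudoaxial C1 methyl, which sets 5α-H (trans ring fusion) and, after oxidation with retention, 6α-OH, while the tetrasubstituted push–pull C8=C9 alkene is inert.

Step 7
Reactants: 10 methyl (3aS,4S,8aR)-7-[(tert-butyldimethylsilyl)oxy]-3,3-(ethylenedioxy)-4-hydroxy-8a-methyl-1,2,3,3a,4,5,8,8a-octahydroazulene-6-carboxylate
Product: 11 methyl (3aS,4S,8aR)-7-[(tert-butyldimethylsilyl)oxy]-4-hydroxy-8a-methyl-3-oxo-1,2,3,3a,4,5,8,8a-octahydroazulene-6-carboxylate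
Conditions: PPTS (0.2 equiv), acetone/H2O 9:1, 45 °C
Reagents that add atoms: water, O
Why: Mild acid hydrolysis of the cyclopentanone ketal through its oxocarbenium ion should spare the β-silyloxy acrylate (a vinylogous carbonate that resists C-protonation) and is weak enough to avoid dehydration of the β-hydroxy ketone and epimerisation at C5.

Step 8
Reactants: 11 methyl (3aS,4S,8aR)-7-[(tert-butyldimethylsilyl)oxy]-4-hydroxy-8a-methyl-3-oxo-1,2,3,3a,4,5,8,8a-octahydroazulene-6-carboxylate
Product: 12 methyl (3R,3aS,4S,8aR)-7-[(tert-butyldimethylsilyl)oxy]-3,4-dihydroxy-8a-methyl-3-(propan-2-yl)-1,2,3,3a,4,5,8,8a-octahydroazulene-6-carboxylate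
Conditions: i-PrMgCl (3 equiv), LaCl3·2LiCl (1 equiv), THF, 0 °C; aq NH4Cl
Reagents that add atoms: isopropylmagnesium chloride, CC(C)[Mg]Cl
Why: Lanthanide-assisted Grignard 1,2-addition suppresses enolisation and β-hydride reduction, and the nucleophile should attack the C4 ketone from the α face, anti to the C1 methyl and to C6 (the β substituent on C5), which gives 4α-i-Pr/4β-OH, while the first equivalent only deprotonates 6-OH and the deactivated ester is not touched.

Step 9
Reactants: 12 methyl (3R,3aS,4S,8aR)-7-[(tert-butyldimethylsilyl)oxy]-3,4-dihydroxy-8a-methyl-3-(propan-2-yl)-1,2,3,3a,4,5,8,8a-octahydroazulene-6-carboxylate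
Product: 14 (1R,4R,5S,6S)-4β,6α-dihydroxydauc-8(14)-en-9-one (exo-methylene ketone), via allylic alcohol 13 (not isolated)
Conditions: DIBAL-H (5 equiv), CH2Cl2, −78 → 0 °C; then 1 M HCl, THF, 0 °C → rt
Reagents that add atoms: none
Why: DIBAL-H reduces the conjugated ester to the allylic alcohol, and acid ionises it to a silyloxy-stabilised allyl cation that loses the silyl group, which unmasks C9=O and turns the former ester carbon into the exocyclic methylene without touching a stereocentre.

Step 10
Reactants: 14 (1R,4R,5S,6S)-4β,6α-dihydroxydauc-8(14)-en-9-one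
Product: 15 (1R,4R,5S,6S)-4β,6α-dihydroxydauc-7-en-9-one
Conditions: RhCl3·3H2O (5 mol %), EtOH, 75 °C
Reagents that add atoms: none
Why: Rhodium hydride addition/β-hydride elimination (exo-to-endo enone isomerisation) moves the double bond to the more substituted conjugated C7=C8 position and makes the methylene the C8 methyl, and because rhodium sits on C8 as an oxa-π-allyl the C6–H bond is not reached and all stereocentres persist.

Step 11
Reactants: 16 (E)-p-coumaric acid
Product: 18 (E)-3-{4-[(tert-butyldimethylsilyl)oxy]phenyl}prop-2-enoic acid, via bis-silylated coumarate 17 (not isolated)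
Conditions: TBSCl (2.5 equiv), imidazole, DMF, rt; then AcOH/THF/H2O, rt
Reagents that add atoms: tert-butyldimethylsilyl chloride, CC(C)(C)[Si](C)(C)Cl
Why: Silylation of both acidic OH groups is followed by selective hydrolysis of the far more labile silyl ester, which leaves the aryl silyl ether and the E alkene unchanged.

Step 12
Reactants: 15 (1R,4R,5S,6S)-4β,6α-dihydroxydauc-7-en-9-one; 18 (E)-3-{4-[(tert-butyldimethylsilyl)oxy]phenyl}prop-2-enoic acid
Product: 19 (1R,4R,5S,6S)-6α-{(E)-3-[4-(tert-butyldimethylsilyloxy)phenyl]prop-2-enoyloxy}-4β-hydroxydauc-7-en-9-one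
Conditions: DCC, DMAP (cat.), CH2Cl2, 0 °C → rt
Reagents that add atoms: none
Why: Steglich esterification acylates only the secondary allylic 6-OH because the hindered tertiary 4-OH is inert, and the C6–O bond is not broken, so the configuration is retained.

Step 13
Reactants: 19 (1R,4R,5S,6S)-6α-{(E)-3-[4-(tert-butyldimethylsilyloxy)phenyl]prop-2-enoyloxy}-4β-hydroxydauc-7-en-9-one
Product: 20 (3R,3aS,4S,8aR)-3-hydroxy-6,8a-dimethyl-7-oxo-3-(propan-2-yl)-1,2,3,3a,4,7,8,8a-octahydroazulen-4-yl (E)-3-(4-hydroxyphenyl)prop-2-enoate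
Conditions: HF·pyridine, THF, 0 °C
Reagents that add atoms: none
Why: Fluoride-induced cleavage of the aryl silyl ether is fast under these weakly acidic conditions, which spare the cinnamate ester, the γ-acyloxy enone and the tertiary alcohol.

**Compound list**
1 | 2-bromo-3-methylcyclopent-2-en-1-one | CC1=C(Br)C(=O)CC1 | starting material
2 | 6-bromo-7-methyl-1,4-dioxaspiro[4.4]non-6-ene | CC1=C(Br)C2(CC1)OCCO2 | intermediate
3 | 6-ethenyl-7-methyl-1,4-dioxaspiro[4.4]non-6-ene | C=CC1=C(C)CCC12OCCO2 | intermediate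
4 | methyl acetoacetate | CC(=O)CC(=O)OC | starting material
5 | methyl 2-diazo-3-oxobutanoate | COC(=O)C(=[N+]=[N-])C(C)=O | intermediate
6 | methyl 3-[(tert-butyldimethylsilyl)oxy]-2-diazobut-3-enoate | COC(=O)C(=[N+]=[N-])C(=C)O[Si](C)(C)C(C)(C)C | intermediate
7 | methyl (1R,2S)-1-{1-[(tert-butyldimethylsilyl)oxy]ethenyl}-2-(7-methyl-1,4-dioxaspiro[4.4]non-6-en-6-yl)cyclopropane-1-carboxylate (siloxyvinyl cis to the cyclopentenyl group) | COC(=O)[C@]1(C(=C)O[Si](C)(C)C(C)(C)C)C[C@H]1C2=C(C)CCC23OCCO3 | intermediate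
8 | methyl (8aR)-7-[(tert-butyldimethylsilyl)oxy]-3,3-(ethylenedioxy)-8a-methyl-1,2,3,5,8,8a-hexahydroazulene-6-carboxylate | COC(=O)C=1CC=C2[C@](C)(CCC23OCCO3)CC=1O[Si](C)(C)C(C)(C)C | intermediate
9 | methyl (3aR,4S,8aR)-4-boranyl-7-[(tert-butyldimethylsilyl)oxy]-3,3-(ethylenedioxy)-8a-methyl-1,2,3,3a,4,5,8,8a-octahydroazulene-6-carboxylate (5α-H, 6α-BH2) | COC(=O)C=1C[C@H](B)[C@@H]2[C@](C)(CCC23OCCO3)CC=1O[Si](C)(C)C(C)(C)C | intermediate
10 | methyl (3aS,4S,8aR)-7-[(tert-butyldimethylsilyl)oxy]-3,3-(ethylenedioxy)-4-hydroxy-8a-methyl-1,2,3,3a,4,5,8,8a-octahydroazulene-6-carboxylate | COC(=O)C=1C[C@H](O)[C@@H]2[C@](C)(CCC23OCCO3)CC=1O[Si](C)(C)C(C)(C)C | intermediate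
11 | methyl (3aS,4S,8aR)-7-[(tert-butyldimethylsilyl)oxy]-4-hydroxy-8a-methyl-3-oxo-1,2,3,3a,4,5,8,8a-octahydroazulene-6-carboxylate | COC(=O)C=1C[C@H](O)[C@@H]2[C@](C)(CCC2=O)CC=1O[Si](C)(C)C(C)(C)C | intermediate
12 | methyl (3R,3aS,4S,8aR)-7-[(tert-butyldimethylsilyl)oxy]-3,4-dihydroxy-8a-methyl-3-(propan-2-yl)-1,2,3,3a,4,5,8,8a-octahydroazulene-6-carboxylate | COC(=O)C=1C[C@H](O)[C@@H]2[C@](C)(CC[C@@]2(O)C(C)C)CC=1O[Si](C)(C)C(C)(C)C | intermediate
13 | (3R,3aS,4S,8aR)-7-[(tert-butyldimethylsilyl)oxy]-6-(hydroxymethyl)-8a-methyl-3-(propan-2-yl)-1,2,3,3a,4,5,8,8a-octahydroazulene-3,4-diol | OCC=1C[C@H](O)[C@@H]2[C@](C)(CC[C@@]2(O)C(C)C)CC=1O[Si](C)(C)C(C)(C)C | intermediate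
14 | (1R,4R,5S,6S)-4β,6α-dihydroxydauc-8(14)-en-9-one | C=C1C[C@H](O)[C@@H]2[C@](C)(CC[C@@]2(O)C(C)C)CC1=O | intermediate
15 | (1R,4R,5S,6S)-4β,6α-dihydroxydauc-7-en-9-one | CC1=C[C@H](O)[C@@H]2[C@](C)(CC[C@@]2(O)C(C)C)CC1=O | intermediate
16 | (E)-p-coumaric acid | OC(=O)/C=C/c1ccc(O)cc1 | starting material
17 | tert-butyldimethylsilyl (E)-3-{4-[(tert-butyldimethylsilyl)oxy]phenyl}prop-2-enoate | CC(C)(C)[Si](C)(C)Oc1ccc(/C=C/C(=O)O[Si](C)(C)C(C)(C)C)cc1 | intermediate
18 | (E)-3-{4-[(tert-butyldimethylsilyl)oxy]phenyl}prop-2-enoic acid | CC(C)(C)[Si](C)(C)Oc1ccc(/C=C/C(=O)O)cc1 | intermediate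
19 | (1R,4R,5S,6S)-6α-{(E)-3-[4-(tert-butyldimethylsilyloxy)phenyl]prop-2-enoyloxy}-4β-hydroxydauc-7-en-9-one | CC1=C[C@H](OC(=O)/C=C/c2ccc(O[Si](C)(C)C(C)(C)C)cc2)[C@@H]2[C@](C)(CC[C@@]2(O)C(C)C)CC1=O | intermediate
20 | (3R,3aS,4S,8aR)-3-hydroxy-6,8a-dimethyl-7-oxo-3-(propan-2-yl)-1,2,3,3a,4,7,8,8a-octahydroazulen-4-yl (E)-3-(4-hydroxyphenyl)prop-2-enoate | CC1=C[C@H](OC(=O)/C=C/c2ccc(O)cc2)[C@@H]2[C@](C)(CC[C@@]2(O)C(C)C)CC1=O | target

Total step count: 13. Longest linear sequence: 10 steps (1, 2, 5, 6, 7, 8, 9, 10, 12, 13).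

**Steps most likely to fail**

Step 5.
- **What may go wrong:** Carbenoid transfer to the crowded vinyl group may be slow. Carbene dimerisation, attack at the vinylogous carbenoid terminus or allylic C–H insertion could then compete. Enantioselection on this diene may be low. The Cope shift may stall because the C1 methyl points into the boat.
- **Fallback (from 3 and 5, back at 8):** The two events are separated. The vinyl group of 3 is cyclopropanated with the diazo keto ester 5 under cobalt(II)/chiral amidoporphyrin metalloradical catalysis. This stepwise radical process has different steric demands and places the ester trans to the ring substituent. It gives the isolable keto ester methyl (1R,2S)-1-acetyl-2-(7-methyl-1,4-dioxaspiro[4.4]non-6-en-6-yl)cyclopropane-1-carboxylate F1. Soft enolisation of its methyl ketone (TBSOTf, Et3N, CH2Cl2) then generates 7, which is heated in toluene until it has rearranged to 8.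

Step 6.
- **What may go wrong:** Hydroboration of an alkene flanked by two fully substituted carbons may be slow, which allows reduction of the ester. Facial selectivity may be poor. The following ketal hydrolysis may cost the enol silane or dehydrate the β-hydroxy ketone.
- **Fallback (from 8, back at 11, bypassing steps 6 and 7):** The much more labile allylic ketal of 8 is hydrolysed first (oxalic acid on silica gel, CH2Cl2). This gives the enone methyl (8aR)-7-[(tert-butyldimethylsilyl)oxy]-8a-methyl-3-oxo-1,2,3,5,8,8a-hexahydroazulene-6-carboxylate F2. Copper(I)-catalysed conjugate borylation follows (B2pin2, CuCl, NaOt-Bu, a chiral bisphosphine matched to the α face, MeOH, THF). It puts boron on C6 and a proton on C5 and gives the 5α-H,6α-(pinacolboryl) ketone F3. Oxidation with NaBO3·4H2O gives 11.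

Step 8.
- **What may go wrong:** The hindered ketone may enolise or be reduced by β-hydride transfer. The β-alkoxide may open by a retro-aldol process. Facial selectivity may be poor.
- **Fallback (from 11, back at 12):** The smaller sp2 nucleophile isopropenylmagnesium bromide with CeCl3 (THF, −78 °C), which has no β-hydride to transfer, is added to 11. This gives the isopropenyl carbinol methyl (3aS,4S,8aR)-7-[(tert-butyldimethylsilyl)oxy]-3β,4-dihydroxy-8a-methyl-3α-(prop-1-en-2-yl)-1,2,3,3a,4,5,8,8a-octahydroazulene-6-carboxylate F4. Its 1,1-disubstituted alkene is then hydrogenated with RhCl(PPh3)3/H2 in benzene, conditions under which the tetrasubstituted push–pull alkene is inert, to give 12.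

**Further compounds**
F1 | step 5 | methyl (1R,2S)-1-acetyl-2-(7-methyl-1,4-dioxaspiro[4.4]non-6-en-6-yl)cyclopropane-1-carboxylate | COC(=O)[C@]1(C(C)=O)C[C@H]1C2=C(C)CCC23OCCO3
F2 | step 6 | methyl (8aR)-7-[(tert-butyldimethylsilyl)oxy]-8a-methyl-3-oxo-1,2,3,5,8,8a-hexahydroazulene-6-carboxylate | COC(=O)C=1CC=C2[C@](C)(CCC2=O)CC=1O[Si](C)(C)C(C)(C)C
F3 | step 6 | 5α-H,6α-(pinacolboryl) ketone: methyl 7-[(tert-butyldimethylsilyl)oxy]-8a-methyl-3-oxo-4-(4,4,5,5-tetramethyl-1,3,2-dioxaborolan-2-yl)-1,2,3,3a,4,5,8,8a-octahydroazulene-6-carboxylate | COC(=O)C=1C[C@H](B2OC(C)(C)C(C)(C)O2)[C@@H]3[C@](C)(CCC3=O)CC=1O[Si](C)(C)C(C)(C)C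
F4 | step 8 | methyl (3aS,4S,8aR)-7-[(tert-butyldimethylsilyl)oxy]-3β,4-dihydroxy-8a-methyl-3α-(prop-1-en-2-yl)-1,2,3,3a,4,5,8,8a-octahydroazulene-6-carboxylate | COC(=O)C=1C[C@H](O)[C@@H]2[C@](C)(CC[C@@]2(O)C(C)=C)CC=1O[Si](C)(C)C(C)(C)C
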